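## Analysis of the target

The target (25) is a resveratrol trimer, C42H32O9, in which six sp3 carbons, labelled here C1 to C6, carry three 4-hydroxyphenyl rings (A1 on C1, A2 on C4, A3 on C6) and are tied together by three resorcinol rings (B1, B2, B3). C1, C2 and C3 close an indane on ring B1; C2, C3, C4, two carbons of ring B2, C5 and two carbons of ring B3 form an eight-membered carbocycle that is trans-fused to the indane along C2–C3; C5, C6 and one oxygen of ring B3 complete a 2,3-dihydrobenzofuran. All six carbons are stereocentres, (1R,2S,3R,4R,5R,6R): ring A1 on C1 and ring B3 on C2 are cis on the indane, C4 on C3 is trans to ring B3, and rings B2 (on C5) and A3 (on C6) are trans on the dihydrofuran. The eight phenols are oxidation-prone and make every ring a nucleophile, the C6–O bond is a 4-oxybenzylic ether that ionises in acid, and C1, C4 and C5 are doubly benzylic methines. The difficulty lies in the medium ring with its four stereocentres, in the contra-thermodynamic cis-1,2-diaryl indane, and in telling nine oxygens apart, one of which becomes the ring oxygen. The strategy rests on the C5–C6 bond: C5 lies in the eight-membered ring between rings B2 and B3 and C6 is an O-benzylic carbon bearing ring A3, so C6 and ring A3 can be drawn from a 4-methoxybenzyl ether on ring B3 and joined to a carbene centred on C5 as the last C–C bond.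

## Retrosynthetic reasoning

25 from 24. The last operation is cleavage of the seven aryl methyl ethers, so the eight phenols are uncovered only at the end. Compound 24 already has the full skeleton and all six stereocentres.

24 from 23. C6 is the one centre that can be adjusted late, because its C–O bond is 4-methoxybenzylic and opens reversibly in acid. The trans ring of 24 is therefore reached from the C6 epimer 23 by equilibration, and the same acid removes the spare 4-methoxybenzyl ether. The insertion need not deliver the trans ring directly, which matters because insertions of this kind are expected to give the cis ring first.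

23 from 22 (key disconnection). The C5–C6 bond is cut. This turns C6 and ring A3 into the CH2–aryl part of a 4-methoxybenzyl ether, a group that is needed on ring B3 anyway, and turns C5 into a diazo carbon derived from a diaryl ketone; no other bond of the dihydrofuran offers this. In the forward direction the carbene at C5 must pick the O–CH2 hydrogens of the ortho ether and one of its own two faces.

22 from 21 from 20. No skeletal bond is cut: the diazo group is traced through the hydrazone 21 to the ketone 20.

20 from 18 and 19; 18 from 17. The two O–CH2 bonds on ring B3 are cut to the bisphenol 18 and the chloride 19. The 4-methoxybenzyl ethers cannot be carried earlier, because each acid step before them would cleave them; benzyl ethers (17) stand in and are exchanged in two steps. Ring B3 carries two identical ethers so that its two positions next to C2 stay equivalent.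

17 from 16 from 15 and 7. The C1–ring A1 bond is cut. Forward, the aryl group is added to the C1 ketone of 15 and the hydroxyl is replaced by hydrogen delivered anti to ring B3, which gives the cis-1,2-diaryl indane that no equilibrating method would give.

15 from 13. The C5–ring B3 bond is cut; forward it is an intramolecular acylation that closes the eight-membered ring. It is placed before the chemistry at C1 on purpose. While C1 is a carbonyl, ring B1 is deactivated and the only activated position within reach is on ring B3; once C1 is reduced, the free position of ring B1 next to C3 would compete through a seven-membered ring.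

13 from 11 and 12. The C2–ring B3 bond is cut; forward it is an enolate arylation that places ring B3 trans to C4. Ring B3 is brought in only after C4 is complete, because its electron-rich ring would capture the C4 cation of step 5.

11 from 10 from 8 and 9. The C4–ring B2 bond is cut; forward the C4 cation alkylates 9 at the position next to its ester. This sets C4 relative to C3 and brings in the carboxyl carbon that becomes C5.

8 from 6 and 7; 6 from 4. The C4–ring A2 bond is cut to an aldehyde, whose carbon is traced to the styryl group of 4.

4 from 2 and 3; 2 from 1. The C3–C4 bond is cut; forward an asymmetric conjugate addition to the indenone 2 sets C3, the only stereocentre introduced by a chiral reagent before the key step. The indenone comes from commercial 1 by dehydrogenation.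

## Alternatives that were turned down

Alternative 1: The two aryl–carbon bonds at C1 and C2 of the indane are cut together. This leaves an indene carrying the future C4 as a silyloxymethyl group on C3, an aryl bromide that already contains the trans-dihydrobenzofuran (C5, C6, rings B2, B3 and A3), and an aryl boron reagent for ring A1. In the forward key step an arylpalladium intermediate adds to C2 of the indene on the face away from the C3 substituent, and the benzylic palladium at C1 is intercepted by the boron reagent, giving A1.
- For it: syn addition anti to the C3 substituent fixes the cis-1,2 and trans-2,3 relationships in one step and by mechanism. That is more secure than the aryl addition and ionic hydrogenation used here (steps 9 and 10).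
- For it: C5 and C6 are made on a simple precursor, so their configuration does not depend on the pucker of a medium ring. On this point the alternative is clearly stronger, and it is also more convergent.
- Against it: in A1 the eight-membered ring is still open. It must be closed by joining C4 to ring B2 through a C4 cation, in the presence of the acid-labile dihydrofuran and three electron-rich rings, with C4 set in that closure.
- Against it: two separately made chiral partners must match, and the benzylic palladium intermediate can escape by β-hydride elimination.
- Comparison: the chosen strategy closes the medium ring by a ketone-forming acylation while nothing acid-sensitive is present and makes the fragile C6–O region last. It pays for this with an uncertain face at C5.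

Alternative 2: Ring B2 is removed as an aryne and the bonds from C4 and C5 to ring B2 are cut. This leaves an indane-fused six-membered β-keto ester in which the C4 ketone carbon and the ester-bearing C5 are bonded directly. In the forward key step the enolate adds to the aryne at the carbon remote from methoxy, the aryl anion attacks the ketone, and the four-membered alkoxide fragments, so that both aryl–carbon bonds form and the ring grows from six to eight members, giving A2.
- For it: one step builds the medium ring and two aryl–carbon bonds, which is better step economy for the ring than steps 5 to 8 here.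
- For it: C5 in A2 is α to an ester and can be equilibrated, a handle the chosen strategy lacks.
- Against it: the regiochemistry rests on the polarisation of an aryne in which only one methoxy group flanks the triple bond.
- Against it: after the key step ring A2 must still be added to the C4 ketone and the oxygen removed with control of C4. The ester at C5 must be rebuilt into C6, ring A3 and the furan oxygen on a ring B3 that carries two different ethers.
- Comparison: the chosen strategy spends more steps on the ring, but after it only one C–C bond remains and that bond comes straight from a protecting group.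

Alternative 3: Ring B1 itself is disconnected: one aromatic C–C bond is opened to a cyclopentanone carrying a 3-oxobutanoyl side chain. In the forward key step aqueous base brings about an intramolecular aldol addition of the terminal methyl carbon to the ring ketone, loss of water and tautomerisation to the resorcinol, giving A3.
- For it: ring B1, the most troublesome spectator nucleophile, is absent during all cation and acylation chemistry. The chosen route has to suppress that competition by the order of its steps (step 8). The two hydroxyls of ring B1 also appear free and distinct from the other oxygens.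
- Against it: the eight-membered ring, the dihydrofuran and all six stereocentres would have to be assembled on a non-aromatic cyclopentanone.
- Against it: C1 and C3 flank carbonyl groups in the precursor and the C1/C2 cis relationship is the unstable one, so aqueous base threatens epimerisation. The triketone can also condense in other directions.
- Comparison: the chosen strategy buys all six arenes and spends its steps on C–C bonds between them. The alternative is stronger only in avoiding competition from ring B1.

Key step: step 15

Assumption: by analogy with related insertions of diaryl carbenes into benzylic ethers, the kinetic product of step 15 is taken to be the 5,6-cis dihydrofuran 23; if the trans isomer forms directly it passes through step 16 unchanged at C6.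

## Route

Step 1
Reactants: 1 5,7-dimethoxy-2,3-dihydro-1H-inden-1-one
Product: 2 5,7-dimethoxy-1H-inden-1-one
Conditions: IBX (2-iodoxybenzoic acid, 1.5 equiv), DMSO–toluene 1:2, 70 °C
Reagents that add atoms: none
Why: Dehydrogenation of a ketone with IBX through its enol introduces the C2–C3 double bond; the two methoxy groups donate into the carbonyl, which tempers the tendency of the indenone to dimerise, and 2 is used at once.

Step 2
Reactants: 2 5,7-dimethoxy-1H-inden-1-one; 3 (E)-2-phenylethenylboronic acid
Product: 4 (3R)-5,7-dimethoxy-3-[(E)-2-phenylethenyl]-2,3-dihydro-1H-inden-1-one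
Conditions: [Rh(OH)(cod)]2 (2.5 mol%), (R)-BINAP (5.5 mol%), 3 (2 equiv), dioxane–H2O 10:1, 35 °C
Reagents that add atoms: none
Why: Hayashi–Miyaura reaction: the alkenylrhodium species formed from 3 adds to the β-carbon of the cyclic enone inside the chiral pocket of the rhodium–BINAP complex and water protonates the rhodium enolate. The R ligand is chosen by analogy with the sense of addition to 2-cyclopentenone so that C3 becomes R; this carbon is the source of all later stereocentres, and the styryl group is a masked formyl group.

Step 3
Reactants: 4 (3R)-5,7-dimethoxy-3-[(E)-2-phenylethenyl]-2,3-dihydro-1H-inden-1-one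
Product: 6 (1S)-4,6-dimethoxy-3-oxo-2,3-dihydro-1H-indene-1-carbaldehyde, via vicinal diol 5 (not isolated)
Conditions: OsO4 (2 mol%), NaIO4 (4 equiv), 2,6-lutidine (2 equiv), dioxane–H2O 3:1, 20 °C
Reagents that add atoms: osmium tetroxide, O=[Os](=O)(=O)=O; sodium periodate, [Na+].[O-]I(=O)(=O)=O
Why: Lemieux–Johnson oxidation: dihydroxylation of the only alkene and periodate cleavage of the diol give the aldehyde, while the ketone-deactivated arene is left alone. The α-aryl aldehyde is configurationally labile, so 6 is taken on crude and cold.

Step 4
Reactants: 6 (1S)-4,6-dimethoxy-3-oxo-2,3-dihydro-1H-indene-1-carbaldehyde; 7 4-methoxyphenylmagnesium bromide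
Product: 8 (3S)-3-[hydroxy(4-methoxyphenyl)methyl]-5,7-dimethoxy-2,3-dihydro-1H-inden-1-one (both carbinol epimers)
Conditions: 7 (1.2 equiv), THF, −78 °C; aqueous NH4Cl
Reagents that add atoms: none
Why: Grignard addition; at −78 °C the aldehyde reacts far faster than the indanone carbonyl, which is a vinylogous ester flanked by a peri methoxy group. The carbinol centre is not controlled and need not be, because it becomes a cation in step 5.

Step 5
Reactants: 8 (3S)-3-[hydroxy(4-methoxyphenyl)methyl]-5,7-dimethoxy-2,3-dihydro-1H-inden-1-one; 9 methyl 3,5-dimethoxybenzoate
Product: 10 methyl 2-[(R)-[(1R)-4,6-dimethoxy-3-oxo-2,3-dihydro-1H-inden-1-yl](4-methoxyphenyl)methyl]-3,5-dimethoxybenzoate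
Conditions: 9 (8 equiv), HBF4·OEt2 (1.5 equiv), CH2Cl2, −78 → −20 °C
Reagents that add atoms: none
Why: Friedel–Crafts alkylation through a secondary 4-methoxybenzylic cation with a stereocentre in the α-position, a reaction type known for high facial selectivity: the cation adopts the conformer with the C3–H bond in its plane and syn to ring A2 (least 1,3-allylic strain), and 9 attacks from the side of the ring CH2 (C2) and not from the side of the peri C–H of ring B1, which gives 4R. Compound 9 reacts at its C2, para to one methoxy group and ortho to the other, as in its halogenation and formylation; ring B1 is switched off by the C1 carbonyl and ring B3 is not yet present, so no other arene competes. The in-plane C3–H bond is orthogonal to the empty orbital, which slows loss of that proton and protects the configuration at C3.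

Step 6
Reactants: 10 methyl 2-[(R)-[(1R)-4,6-dimethoxy-3-oxo-2,3-dihydro-1H-inden-1-yl](4-methoxyphenyl)methyl]-3,5-dimethoxybenzoate
Product: 11 2-[(R)-[(1R)-4,6-dimethoxy-3-oxo-2,3-dihydro-1H-inden-1-yl](4-methoxyphenyl)methyl]-3,5-dimethoxybenzoic acid
Conditions: LiOH (5 equiv), THF–MeOH–H2O 3:1:1, 50 °C; then aqueous HCl to pH 2
Reagents that add atoms: lithium hydroxide, [Li+].[OH-]
Why: Saponification of a benzoate with one ortho substituent. The ester is cleaved before step 7 because the ketone enolate would otherwise attack it in a six-membered Claisen condensation.

Step 7
Reactants: 11 2-[(R)-[(1R)-4,6-dimethoxy-3-oxo-2,3-dihydro-1H-inden-1-yl](4-methoxyphenyl)methyl]-3,5-dimethoxybenzoic acid; 12 1-bromo-3,5-bis(benzyloxy)benzene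
Product: 13 2-[(R)-[(1S,2R)-2-[3,5-bis(benzyloxy)phenyl]-4,6-dimethoxy-3-oxo-2,3-dihydro-1H-inden-1-yl](4-methoxyphenyl)methyl]-3,5-dimethoxybenzoic acid (aryl group and C4 substituent trans)
Conditions: 12 (1.3 equiv), Pd(OAc)2 (5 mol%), XPhos (10 mol%), NaOtBu (3.5 equiv), dioxane, 80 °C; then aqueous HCl
Reagents that add atoms: none
Why: Palladium-catalysed α-arylation of a ketone enolate; the first equivalent of base turns the acid into an inert carboxylate. The aryl group enters anti to the large substituent on the neighbouring carbon, and the acidic α-aryl ketone equilibrates under the basic conditions to the same trans isomer, which sets C2.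

Step 8
Reactants: 13 2-[(R)-[(1S,2R)-2-[3,5-bis(benzyloxy)phenyl]-4,6-dimethoxy-3-oxo-2,3-dihydro-1H-inden-1-yl](4-methoxyphenyl)methyl]-3,5-dimethoxybenzoic acid
Product: 15 (2R,3S,4R)-diketone with the eight-membered ring closed (C1 and C5 carbonyl; ring B3 as bis(benzyl) ether), via mixed trifluoroacetic anhydride 14 (not isolated)
Conditions: (CF3CO)2O (3 equiv), CH2Cl2, 0 → 20 °C
Reagents that add atoms: none
Why: Intramolecular Friedel–Crafts acylation by the mixed anhydride; the two positions of ring B3 next to C2 are equivalent and each is activated by an ortho and a para benzyloxy group, so ring B3 offers no regiochemical choice. The closure is run at the indanone stage on purpose: the C1 carbonyl deactivates ring B1 and suppresses the seven-membered closure at its free position next to C3. The six-membered anthrone closure onto ring A2 would need an unactivated position meta to methoxy, and C-acylation of the enol at C2 would build a quaternary centre.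

Step 9
Reactants: 15 (2R,3S,4R)-diketone with the eight-membered ring closed; 7 4-methoxyphenylmagnesium bromide
Product: 16 (1R,2R,3S,4R)-tertiary alcohol at C1 (ring A1 on C1, hydroxyl cis to ring B3; C5 still a ketone)
Conditions: 7 (3 equiv), LaCl3·2LiCl (1.1 equiv), THF, −40 → 0 °C; aqueous NH4Cl
Reagents that add atoms: none
Why: 1,2-Addition of an aryl Grignard reagent promoted by LaCl3·2LiCl, which favours addition over enolisation of the α-aryl ketone. The C5 ketone has three ortho substituents and is twisted and shielded like a mesityl ketone, so only C1 should react; the aryl group is expected to enter anti to ring B3, and the carbinol configuration is erased in step 10.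

Step 10
Reactants: 16 (1R,2R,3S,4R)-tertiary alcohol at C1
Product: 17 (1R,2S,3R,4R)-ketone at C5 with ring B3 as bis(benzyl) ether (ring A1 cis to ring B3)
Conditions: Et3SiH (5 equiv), CF3CO2H (5 equiv), CH2Cl2, −40 → 0 °C
Reagents that add atoms: none
Why: Ionic hydrogenation: acid ionises the tertiary, doubly benzylic alcohol to a cation stabilised by ring A1 and by the ortho and para methoxy groups of ring B1, and Et3SiH delivers hydride to C1 from the face anti to ring B3 on the adjacent carbon. This places ring A1 cis to ring B3, the less stable arrangement. The benzyl ethers and the hindered C5 ketone should survive the short, cold exposure.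

Step 11
Reactants: 17 (1R,2S,3R,4R)-ketone at C5 with ring B3 as bis(benzyl) ether
Product: 18 (1R,2S,3R,4R)-ketone at C5 with two free hydroxyls on ring B3
Conditions: H2 (1 atm), Pd/C (10 wt%), EtOAc–MeOH 1:1, 20 °C
Reagents that add atoms: none
Why: Hydrogenolysis of the two benzyl ethers; the twisted diaryl ketone and the methyl ethers are inert under these conditions. The benzyl groups have served as acid-stable placeholders through steps 8 to 10.

Step 12
Reactants: 18 (1R,2S,3R,4R)-ketone at C5 with two free hydroxyls on ring B3; 19 4-methoxybenzyl chloride
Product: 20 (1R,2S,3R,4R)-ketone at C5 with ring B3 as bis(4-methoxybenzyl) ether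
Conditions: 19 (2.5 equiv), K2CO3 (4 equiv), n-Bu4NI (0.1 equiv), DMF, 50 °C
Reagents that add atoms: none
Why: Williamson ether synthesis on both phenols. The ether ortho to C5 will supply C6 and ring A3; the para ether is a spectator.

Step 13
Reactants: 20 (1R,2S,3R,4R)-ketone at C5 with ring B3 as bis(4-methoxybenzyl) ether
Product: 21 hydrazone of 20 at C5
Conditions: N2H4·H2O (30 equiv), AcOH (cat.), n-BuOH, 110 °C
Reagents that add atoms: hydrazine monohydrate, NN.O
Why: Condensation of a non-enolisable ketone with hydrazine; the ethers are stable to the reagent. The carbonyl is hindered, so a large excess and a high-boiling alcohol are used.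

Step 14
Reactants: 21 hydrazone of 20 at C5
Product: 22 eight-membered cyclic diaryldiazomethane (diazo carbon C5, ring B3 as bis(4-methoxybenzyl) ether)
Conditions: activated MnO2 (8 equiv), CH2Cl2, 0 °C, dark; filtered through Celite and used as a cold solution
Reagents that add atoms: none
Why: Dehydrogenation of a hydrazone by MnO2 gives the diaryldiazomethane, which is stabilised by its two aryl groups and handled only in solution.

Step 15
Reactants: 22 eight-membered cyclic diaryldiazomethane
Product: 23 (1R,2S,3R,4R,5R,6S)-heptamethyl ether 4-methoxybenzyl ether with a 5,6-cis dihydrofuran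
Conditions: Rh2(PTAD)4 (1 mol%, enantiomer as required to give 5R), CH2Cl2, −20 → 20 °C, slow addition of 22
Reagents that add atoms: none
Why: The diazo carbon of 22 loses its nitrogen on the dirhodium tetracarboxylate and becomes an electrophilic diaryl carbene that has no α-hydrogen and so cannot undergo a 1,2-shift. Carbon C5 takes one hydrogen of the O–CH2 group of the ortho 4-methoxybenzyl ether, five atoms away, through a hydride-transfer-like three-centre transition state, and the C5–C6 bond closes at once; this is the known dirhodium-catalysed insertion of diaryl carbenes into benzylic ether C–H bonds that gives 2,3-dihydrobenzofurans. The ring closes as a five-membered ring by 1,5-insertion, the only size within reach, because the second 4-methoxybenzyl ether is para to C5 and insertion into the C–H bonds at C2 or C4 would give four-membered rings. At C5 the configuration follows from the face of ring B3 on which ring B2 lies when the hydrogen is transferred, since the new ring forms in the plane of ring B3; the trans ring fusion and C4 leave the eight-membered ring two puckers, and the chiral pocket of the catalyst is relied on to favour the transition state that gives 5R. At C6 the insertion is expected to place rings B2 and A3 cis, the usual kinetic outcome of this reaction type with either catalyst enantiomer, and this centre is corrected in step 16. The step therefore needs one C–H site (secured by distance and by the hydridic, oxygen- and aryl-activated character of that bond), one carbene face (ring pucker plus catalyst), and suppression of azine and carbene dimer (slow addition, bulky carboxylate ligands).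

Step 16
Reactants: 23 (1R,2S,3R,4R,5R,6S)-heptamethyl ether 4-methoxybenzyl ether with a 5,6-cis dihydrofuran
Product: 24 (1R,2S,3R,4R,5R,6R)-heptamethyl ether of the target (5,6-trans dihydrofuran, free hydroxyl on ring B3)
Conditions: CF3CO2H (10 equiv), pentamethylbenzene (5 equiv), CH2Cl2, 0 → 20 °C
Reagents that add atoms: none
Why: Acid ionises both 4-methoxybenzylic C–O bonds: the aryl 4-methoxybenzyl ether is cleaved and its cation is captured by pentamethylbenzene, and the C6–O bond of the dihydrofuran opens reversibly to a benzylic cation that recloses on the phenol to the more stable 5,6-trans ring. C5 has no leaving group and is not touched.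

Step 17
Reactants: 24 (1R,2S,3R,4R,5R,6R)-heptamethyl ether of the target
Product: 25 target
Conditions: BBr3 (20 equiv), CH2Cl2, −78 → 20 °C; then MeOH, H2O
Reagents that add atoms: none
Why: Cleavage of the seven aryl methyl ethers by BBr3 through aryloxyboranes that are hydrolysed on work-up. The trans dihydrofuran is the thermodynamic form, so any reversible opening at C6 under the Lewis acid returns the same isomer.

## Compound list

1 | 5,7-dimethoxy-2,3-dihydro-1H-inden-1-one | COc1cc(OC)c2C(=O)CCc2c1 | starting material
2 | 5,7-dimethoxy-1H-inden-1-one | COc1cc(OC)c2C(=O)C=Cc2c1 | intermediate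
3 | (E)-2-phenylethenylboronic acid | OB(O)/C=C/c1ccccc1 | starting material
4 | (3R)-5,7-dimethoxy-3-[(E)-2-phenylethenyl]-2,3-dihydro-1H-inden-1-one | c1ccccc1/C=C/[C@H]1CC(=O)c2c(OC)cc(OC)cc21 | intermediate
5 | (3S)-3-(1,2-dihydroxy-2-phenylethyl)-5,7-dimethoxy-2,3-dihydro-1H-inden-1-one, mixture at the two carbinol carbons, not isolated | OC(c1ccccc1)C(O)[C@H]1CC(=O)c2c(OC)cc(OC)cc21 | intermediate
6 | (1S)-4,6-dimethoxy-3-oxo-2,3-dihydro-1H-indene-1-carbaldehyde | O=C[C@H]1CC(=O)c2c(OC)cc(OC)cc21 | intermediate
7 | 4-methoxyphenylmagnesium bromide | COc1ccc([Mg]Br)cc1 | starting material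
8 | (3S)-3-[hydroxy(4-methoxyphenyl)methyl]-5,7-dimethoxy-2,3-dihydro-1H-inden-1-one, both carbinol epimers | COc1ccc(C(O)[C@H]2CC(=O)c3c(OC)cc(OC)cc32)cc1 | intermediate
9 | methyl 3,5-dimethoxybenzoate | COC(=O)c1cc(OC)cc(OC)c1 | starting material
10 | methyl 2-[(R)-[(1R)-4,6-dimethoxy-3-oxo-2,3-dihydro-1H-inden-1-yl](4-methoxyphenyl)methyl]-3,5-dimethoxybenzoate | COC(=O)c1cc(OC)cc(OC)c1[C@@H](c1ccc(OC)cc1)[C@H]1CC(=O)c2c(OC)cc(OC)cc21 | intermediate
11 | 2-[(R)-[(1R)-4,6-dimethoxy-3-oxo-2,3-dihydro-1H-inden-1-yl](4-methoxyphenyl)methyl]-3,5-dimethoxybenzoic acid | OC(=O)c1cc(OC)cc(OC)c1[C@@H](c1ccc(OC)cc1)[C@H]1CC(=O)c2c(OC)cc(OC)cc21 | intermediate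
12 | 1-bromo-3,5-bis(benzyloxy)benzene | Brc1cc(OCc2ccccc2)cc(OCc2ccccc2)c1 | starting material
13 | 2-[(R)-[(1S,2R)-2-[3,5-bis(benzyloxy)phenyl]-4,6-dimethoxy-3-oxo-2,3-dihydro-1H-inden-1-yl](4-methoxyphenyl)methyl]-3,5-dimethoxybenzoic acid, 1,2-trans on the indanone | OC(=O)c1cc(OC)cc(OC)c1[C@@H](c1ccc(OC)cc1)[C@H]1[C@H](c3cc(OCc4ccccc4)cc(OCc4ccccc4)c3)C(=O)c2c(OC)cc(OC)cc21 | intermediate
14 | mixed anhydride of 13 with trifluoroacetic acid, not isolated | FC(F)(F)C(=O)OC(=O)c1cc(OC)cc(OC)c1[C@@H](c1ccc(OC)cc1)[C@H]1[C@H](c3cc(OCc4ccccc4)cc(OCc4ccccc4)c3)C(=O)c2c(OC)cc(OC)cc21 | intermediate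
15 | (2R,3S,4R)-diketone: C1 of the indane is C=O, C2 bears ring B3, C3 bears C4; C4 bears ring A2 (4-methoxyphenyl) and ring B2; C5 is a C=O between rings B2 and B3 and closes the eight-membered ring; rings B1 and B2 are dimethyl ethers, ring B3 is a bis(benzyl) ether; C2/C3 fusion trans | O=C2c3c(OC)cc(OC)cc3[C@H]3[C@H](c4ccc(OC)cc4)c4c(OC)cc(OC)cc4C(=O)c4c(OCc5ccccc5)cc(OCc5ccccc5)cc4[C@H]23 | intermediate
16 | (1R,2R,3S,4R)-tertiary alcohol: as 15, but C1 carries hydroxyl (cis to ring B3) and ring A1 (4-methoxyphenyl) | COc1ccc([C@@]2(O)c3c(OC)cc(OC)cc3[C@H]3[C@H](c4ccc(OC)cc4)c4c(OC)cc(OC)cc4C(=O)c4c(OCc5ccccc5)cc(OCc5ccccc5)cc4[C@H]23)cc1 | intermediate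
17 | (1R,2S,3R,4R)-C5 ketone: C1 carries H and ring A1 cis to ring B3; ring B3 as bis(benzyl) ether | COc1ccc([C@@H]2c3c(OC)cc(OC)cc3[C@H]3[C@H](c4ccc(OC)cc4)c4c(OC)cc(OC)cc4C(=O)c4c(OCc5ccccc5)cc(OCc5ccccc5)cc4[C@H]23)cc1 | intermediate
18 | (1R,2S,3R,4R)-C5 ketone with two free hydroxyls on ring B3 | COc1ccc([C@@H]2c3c(OC)cc(OC)cc3[C@H]3[C@H](c4ccc(OC)cc4)c4c(OC)cc(OC)cc4C(=O)c4c(O)cc(O)cc4[C@H]23)cc1 | intermediate
19 | 4-methoxybenzyl chloride | COc1ccc(CCl)cc1 | starting material
20 | (1R,2S,3R,4R)-C5 ketone with ring B3 as bis(4-methoxybenzyl) ether | COc1ccc([C@@H]2c3c(OC)cc(OC)cc3[C@H]3[C@H](c4ccc(OC)cc4)c4c(OC)cc(OC)cc4C(=O)c4c(OCc5ccc(OC)cc5)cc(OCc5ccc(OC)cc5)cc4[C@H]23)cc1 | intermediate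
21 | hydrazone of 20 at C5 | COc1ccc([C@@H]2c3c(OC)cc(OC)cc3[C@H]3[C@H](c4ccc(OC)cc4)c4c(OC)cc(OC)cc4C(=NN)c4c(OCc5ccc(OC)cc5)cc(OCc5ccc(OC)cc5)cc4[C@H]23)cc1 | intermediate
22 | (1R,2S,3R,4R)-eight-membered cyclic diaryldiazomethane, diazo carbon C5, ring B3 as bis(4-methoxybenzyl) ether | COc1ccc([C@@H]2c3c(OC)cc(OC)cc3[C@H]3[C@H](c4ccc(OC)cc4)c4c(OC)cc(OC)cc4C(=[N+]=[N-])c4c(OCc5ccc(OC)cc5)cc(OCc5ccc(OC)cc5)cc4[C@H]23)cc1 | intermediate
23 | (1R,2S,3R,4R,5R,6S)-heptamethyl ether 4-methoxybenzyl ether, rings B2 and A3 cis on the dihydrofuran | COc1ccc([C@@H]2c3c(OC)cc(OC)cc3[C@H]3[C@H](c4ccc(OC)cc4)c4c(OC)cc(OC)cc4[C@@H]4c5c(cc(OCc6ccc(OC)cc6)cc5[C@H]23)O[C@@H]4c2ccc(OC)cc2)cc1 | intermediate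
24 | (1R,2S,3R,4R,5R,6R)-heptamethyl ether of the target, trans dihydrofuran, free hydroxyl on ring B3 para to C5 | COc1ccc([C@@H]2c3c(OC)cc(OC)cc3[C@H]3[C@H](c4ccc(OC)cc4)c4c(OC)cc(OC)cc4[C@@H]4c5c(cc(O)cc5[C@H]23)O[C@H]4c2ccc(OC)cc2)cc1 | intermediate
25 | target, (1R,2S,3R,4R,5R,6R) | Oc1ccc([C@@H]2c3c(O)cc(O)cc3[C@H]3[C@H](c4ccc(O)cc4)c4c(O)cc(O)cc4[C@@H]4c5c(cc(O)cc5[C@H]23)O[C@H]4c2ccc(O)cc2)cc1 | target

## Step count and least certain steps

Total step count: 17. Longest linear sequence: 17 steps (from 1 to 25); compounds 3, 7, 9, 12 and 19 are bought.

Step 15 (key step). The most likely failure is insertion through the other pucker of the eight-membered ring, which would give the C5 epimer; this centre cannot be corrected afterwards. The configuration at C5 rests on a conformational preference of a medium ring, not on a covalent constraint. A simple model of 1,3-allylic strain at C2 does not clearly favour the pucker that is needed over the one in which the C2–H bond is turned toward C5, so the outcome depends on how strongly the catalyst discriminates between the two transition states. Azine formation and carbene dimerisation are the secondary risks.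

The fallback sets out from 18 and returns at 24; it sets C5 by a reversible protonation instead of an irreversible insertion. Both phenols of 18 are acylated with 4-methoxybenzoyl chloride (Et3N, DMAP) to the bis(4-methoxybenzoate) F1. Low-valent titanium (TiCl3, Zn, DME, reflux) couples the C5 ketone with the ortho ester carbonyl in a McMurry-type keto ester coupling to the 2-(4-methoxyphenyl)benzofuran F2, in which C5 and C6 are sp2. Ionic hydrogenation (Et3SiH, CF3CO2H) protonates C5 reversibly and reduces the oxocarbenium ion at C6; after equilibration at C6 in the acid this should give the trans dihydrobenzofuran 4-methoxybenzoate F3. Methanolysis of the remaining ester (K2CO3, MeOH) then gives 24.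

Step 5. Three things can go wrong together: attack of the cation on 9 at the position between its two methoxy groups, attack on the wrong face of the cation (C4 epimer), and reversible loss of the C3 proton from the cation, which would erode the enantiomeric purity because C3 is the only other stereocentre at this stage. The nucleophile is a deactivated arene, so the cation lives longer than with the electron-rich arenes usually used in this reaction type.

The fallback sets out from 6 and returns at 11; it reverses the roles of the two rings at C4. The aryl Grignard reagent made from methyl 2-bromo-3,5-dimethoxybenzoate by bromine–magnesium exchange (i-PrMgCl·LiCl, −20 °C) adds to aldehyde 6, and the alkoxide closes onto the ester to give the phthalide F4. The bond to ring B2 is then fixed at the right position by the bromide. Ionisation of the lactone C–O bond (BF3·OEt2 in anisole) gives a C4 cation stabilised by ring B2, which anisole attacks at its para position to give acid 11 directly. Because the in-plane aryl group and the incoming aryl group are exchanged, the same facial preference gives the opposite configuration at C4, so this variant is the one to use if step 5 delivers the C4 epimer.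

Step 10. The likely failure is reduction at the wrong place or from the wrong face. The C5 ketone oxygen sits six atoms from C1 and can capture the C1 cation (or form a hemiketal with the C1 hydroxyl); hydride transfer to the resulting oxocarbenium ion would give a cyclic ether. The substituent on C3 also shields the face of C1 from which hydride should come, though less than ring B3 shields the other.

The fallback sets out from 16 and returns at 18. Alcohol 16 is hydrogenolysed over Pd(OH)2/C under H2 in EtOAc–EtOH without acid. The benzylic C1–O bond and both benzyl ethers are cleaved in one operation; carbon–oxygen hydrogenolysis on palladium goes mainly with inversion, which from the expected carbinol epimer again places ring A1 cis to ring B3. No new compound is made.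

Step 13. The likely failure is that condensation does not proceed, because the C5 carbonyl carries three ortho substituents and is held twisted in the ring.

The fallback sets out from 20 and returns at 21. Ketone 20 is converted with Lawesson's reagent (toluene, 90 °C) into the thioketone F5, whose C=S bond is longer and far more reactive toward nitrogen nucleophiles. Hydrazine hydrate in THF at 20 °C then gives hydrazone 21 with loss of hydrogen sulfide.

## Further compounds

F1 | step 15 | bis(4-methoxybenzoate) of 18 (both hydroxyls of ring B3 acylated) | COc1ccc([C@@H]2c3c(OC)cc(OC)cc3[C@H]3[C@H](c4ccc(OC)cc4)c4c(OC)cc(OC)cc4C(=O)c4c(OC(=O)c5ccc(OC)cc5)cc(OC(=O)c5ccc(OC)cc5)cc4[C@H]23)cc1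
F2 | step 15 | (1R,2S,3R,4R)-2-(4-methoxyphenyl)benzofuran with C5 and C6 as furan carbons and a 4-methoxybenzoate on ring B3 | COc1ccc([C@@H]2c3c(OC)cc(OC)cc3[C@H]3[C@H](c4ccc(OC)cc4)c4c(OC)cc(OC)cc4-c4c5c(cc(OC(=O)c6ccc(OC)cc6)cc5[C@H]23)oc4-c2ccc(OC)cc2)cc1
F3 | step 15 | (1R,2S,3R,4R,5R,6R)-heptamethyl ether 4-methoxybenzoate of the target (trans dihydrofuran) | COc1ccc([C@@H]2c3c(OC)cc(OC)cc3[C@H]3[C@H](c4ccc(OC)cc4)c4c(OC)cc(OC)cc4[C@@H]4c5c(cc(OC(=O)c6ccc(OC)cc6)cc5[C@H]23)O[C@H]4c2ccc(OC)cc2)cc1
F4 | step 5 | 3-[(1S)-4,6-dimethoxy-3-oxo-2,3-dihydro-1H-inden-1-yl]-4,6-dimethoxy-2-benzofuran-1(3H)-one, both epimers at the lactone carbon | O=C1OC([C@H]2CC(=O)c3c(OC)cc(OC)cc32)c2c(OC)cc(OC)cc12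
F0 | step 10 | none | none
F5 | step 13 | thioketone of 20 (C5 is C=S) | COc1ccc([C@@H]2c3c(OC)cc(OC)cc3[C@H]3[C@H](c4ccc(OC)cc4)c4c(OC)cc(OC)cc4C(=S)c4c(OCc5ccc(OC)cc5)cc(OCc5ccc(OC)cc5)cc4[C@H]23)cc1
A1 | alternative 1 | cis-1,2-diaryl indane with a trans tert-butyldimethylsilyloxymethyl group at C3, ring B3 already part of the trans dihydrobenzofuran | COc1ccc([C@@H]2c3c(OC)cc(OC)cc3[C@@H](CO[Si](C)(C)C(C)(C)C)[C@@H]2c2cc(OC)cc3O[C@@H](c4ccc(OC)cc4)[C@H](c4cc(OC)cc(OC)c4)c23)cc1
A2 | alternative 2 | dibenzo-fused eight-membered keto ester (ketone at C4, methyl ester on C5) | COc1ccc([C@@H]2c3c(OC)cc(OC)cc3[C@H]3C(=O)c4c(OC)cc(OC)cc4[C@@H](C(=O)OC)c4c(OCc5ccccc5)cc(OC)cc4[C@H]23)cc1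
A3 | alternative 3 | hexamethyl ether of the target with free hydroxyls on ring B1 | COc1ccc([C@@H]2c3c(O)cc(O)cc3[C@H]3[C@H](c4ccc(OC)cc4)c4c(OC)cc(OC)cc4[C@@H]4c5c(cc(OC)cc5[C@H]23)O[C@H]4c2ccc(OC)cc2)cc1
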